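**Plan**
- Retrosynthesis: the four benzyl ethers are removed last. Ring E, the phenol ring that joins C3 of the 7-methoxyflavone to C2 of the 5,7-dihydroxychromone, is then cut at two bonds, C1–C2 and C5–C6 (C1 carries the chromone, C3 the flavone, C4 the OH).
- Enabling feature: in ring E the OH on C4 is para to C1 (bonded to the electron-poor chromone C2) and ortho to C3 (bonded to flavone C3). This 1,3,4 pattern is what a 2-flavonyl-1-amino-3-silyloxybutadiene and a terminal alkyne on chromone C2 deliver.
- Forward, dienophile: the pyranone ring of the chromone is closed by oxalate Claisen condensation and cyclodehydration, and the ester is taken to the ethynyl group.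
- Forward, diene: the pyranone ring of the flavone is closed from an aroylated, C-allylated acetophenone, and the allyl group is converted to the aminosilyloxydiene.
- Ring E is formed last by (4+2) cycloaddition and aromatisation, followed by global hydrogenolysis.
- Stereochemistry: the target has no stereocentre; the only selectivity issues are the regiochemistry of the cycloaddition and the E geometry of the aminodiene.

Key step: step 13

Assumption: the enaminone and the derived diene are taken as the E isomers (amino group trans to the acyl or silyloxyvinyl carbon), the geometry that places the amino group on the outside of the s-cis diene.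

**Step 1**
Reactants: 1 2,4,6-trihydroxyacetophenone
Product: 2 1-[2,4-bis(benzyloxy)-6-hydroxyphenyl]ethan-1-one
Conditions: BnBr (2.1 equiv), K2CO3, DMF, rt
Reagents that add atoms: benzyl bromide, BrCc1ccccc1
Why: Williamson etherification should stop after two benzyl groups because the last ortho hydroxyl is hydrogen-bonded to the acetyl carbonyl and is far less nucleophilic.

**Step 2**
Reactants: 2 1-[2,4-bis(benzyloxy)-6-hydroxyphenyl]ethan-1-one; 3 diethyl oxalate
Product: 5 ethyl 5,7-bis(benzyloxy)-4-oxo-4H-chromene-2-carboxylate, via diketo ester 4 (not isolated)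
Conditions: NaOEt, EtOH, reflux; then HCl in EtOH, 50 °C
Reagents that add atoms: none
Why: Claisen condensation of the methyl ketone enolate with the oxalate gives the 2,4-dioxobutanoate, and acid-catalysed cyclodehydration through the chelated phenol then closes the pyranone, the standard route to chromone-2-carboxylates.

**Step 3**
Reactants: 5 ethyl 5,7-bis(benzyloxy)-4-oxo-4H-chromene-2-carboxylate
Product: 6 5,7-bis(benzyloxy)-2-(hydroxymethyl)-4H-chromen-4-one
Conditions: NaBH4, EtOH–THF, 0 °C
Reagents that add atoms: none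
Why: chemoselective borohydride reduction is expected because the ester on the electron-poor C2 is activated, whereas the pyranone carbonyl is a vinylogous ester and reacts slowly at 0 °C.

**Step 4**
Reactants: 6 5,7-bis(benzyloxy)-2-(hydroxymethyl)-4H-chromen-4-one
Product: 7 5,7-bis(benzyloxy)-4-oxo-4H-chromene-2-carbaldehyde
Conditions: Dess–Martin periodinane, CH2Cl2, rt
Reagents that add atoms: none
Why: Dess–Martin oxidation converts the primary allylic-type alcohol to the aldehyde under neutral, anhydrous conditions that leave the benzyl ethers and the pyranone untouched.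

**Step 5**
Reactants: 7 5,7-bis(benzyloxy)-4-oxo-4H-chromene-2-carbaldehyde; 8 (trimethylsilyl)diazomethane
Product: 9 5,7-bis(benzyloxy)-2-ethynyl-4H-chromen-4-one
Conditions: 8 (1.2 equiv), LiN(i-Pr)2, THF, −78 °C; then 7, −78 → 0 °C; aqueous work-up
Reagents that add atoms: none
Why: in the Colvin rearrangement the lithiated silyldiazomethane adds to the aldehyde (much more electrophilic than the pyranone carbonyl), Peterson elimination gives a diazoalkene, and loss of N2 with a 1,2-hydrogen shift in the alkylidene carbene gives the terminal alkyne without any protic nucleophile present.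

**Step 6**
Reactants: 10 1-(2,6-dihydroxy-4-methoxyphenyl)ethan-1-one
Product: 11 1-[2-(benzyloxy)-6-hydroxy-4-methoxyphenyl]ethan-1-one
Conditions: BnBr (1.05 equiv), K2CO3, acetone, reflux
Reagents that add atoms: benzyl bromide, BrCc1ccccc1
Why: Williamson mono-benzylation of the two equivalent hydroxyls should stop after one, since the remaining hydroxyl is then chelated to the carbonyl.

**Step 7**
Reactants: 11 1-[2-(benzyloxy)-6-hydroxy-4-methoxyphenyl]ethan-1-one; 12 4-(benzyloxy)benzoyl chloride
Product: 13 1-[2-(benzyloxy)-6-hydroxy-4-methoxyphenyl]-3-[4-(benzyloxy)phenyl]propane-1,3-dione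
Conditions: LiN(SiMe3)2 (3.2 equiv), THF, −78 → −10 °C; then 12, −78 °C → rt; 1 M HCl work-up
Reagents that add atoms: none
Why: the lithium phenoxide-enolate dianion is aroylated at carbon, a one-flask Baker–Venkataraman-type acylation, and the third equivalent of base removes the acidic diketone proton so that the product is protected from further acylation.

**Step 8**
Reactants: 13 1-[2-(benzyloxy)-6-hydroxy-4-methoxyphenyl]-3-[4-(benzyloxy)phenyl]propane-1,3-dione; 14 allyl methyl carbonate
Product: 15 2-allyl-1-[2-(benzyloxy)-6-hydroxy-4-methoxyphenyl]-3-[4-(benzyloxy)phenyl]propane-1,3-dione (racemic)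
Conditions: Pd(PPh3)4 (5 mol%), THF, rt
Reagents that add atoms: none
Why: in the Tsuji–Trost allylation zerovalent palladium ionises the carbonate, the methoxide released deprotonates the 1,3-diketone, and this soft carbon nucleophile attacks the allyl complex at carbon under neutral conditions; any O-allylation of the chelated phenol is reversible.

**Step 9**
Reactants: 15 2-allyl-1-[2-(benzyloxy)-6-hydroxy-4-methoxyphenyl]-3-[4-(benzyloxy)phenyl]propane-1,3-dione
Product: 16 3-allyl-5-(benzyloxy)-2-[4-(benzyloxy)phenyl]-7-methoxy-4H-chromen-4-one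
Conditions: p-TsOH·H2O (10 mol%), toluene, 80 °C
Reagents that add atoms: none
Why: acid-catalysed cyclodehydration (the phenol adds to the aroyl ketone and the hemiketal loses water) is the usual closing step of a Baker–Venkataraman flavone synthesis and removes the labile stereocentre of 15.

**Step 10**
Reactants: 16 3-allyl-5-(benzyloxy)-2-[4-(benzyloxy)phenyl]-7-methoxy-4H-chromen-4-one
Product: 17 5-(benzyloxy)-2-[4-(benzyloxy)phenyl]-7-methoxy-3-(2-oxopropyl)-4H-chromen-4-one
Conditions: PdCl2 (cat.), CuCl (cat.), O2 (1 atm), DMF–H2O (7:1), rt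
Reagents that add atoms: water, O
Why: Tsuji–Wacker oxidation should give the methyl ketone by Markovnikov hydroxypalladation of the terminal alkene with water and β-hydride elimination, as for other ketones carrying an allyl group two carbons from the carbonyl, with O2 and CuCl reoxidising palladium.

**Step 11**
Reactants: 17 5-(benzyloxy)-2-[4-(benzyloxy)phenyl]-7-methoxy-3-(2-oxopropyl)-4H-chromen-4-one; 18 N,N-dimethylformamide dimethyl acetal
Product: 19 (E)-3-{5-(benzyloxy)-2-[4-(benzyloxy)phenyl]-7-methoxy-4-oxo-4H-chromen-3-yl}-4-(dimethylamino)but-3-en-2-one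
Conditions: 18 (2 equiv), toluene, 90 °C
Reagents that add atoms: none
Why: aminomethylenation with the formamide acetal takes place at the more acidic methylene between the ketone and the chromone C3, as with arylacetones, and the push–pull alkene settles in the E geometry.

**Step 12**
Reactants: 19 (E)-3-{5-(benzyloxy)-2-[4-(benzyloxy)phenyl]-7-methoxy-4-oxo-4H-chromen-3-yl}-4-(dimethylamino)but-3-en-2-one
Product: 20 5-(benzyloxy)-2-[4-(benzyloxy)phenyl]-3-[(1E)-3-(tert-butyldimethylsilyloxy)-1-(dimethylamino)buta-1,3-dien-2-yl]-7-methoxy-4H-chromen-4-one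
Conditions: KN(SiMe3)2, THF, −78 °C; then t-BuMe2SiCl, −78 °C → rt; filtration under argon, used crude
Reagents that add atoms: tert-butyldimethylsilyl chloride, CC(C)(C)[Si](C)(C)Cl
Why: kinetic deprotonation of the only acidic site, the methyl group of the vinylogous amide, and O-silylation of the resulting enolate is the standard preparation of 1-amino-3-silyloxybutadienes and leaves the enamine geometry unchanged.

**Step 13**
Reactants: 20 5-(benzyloxy)-2-[4-(benzyloxy)phenyl]-3-[(1E)-3-(tert-butyldimethylsilyloxy)-1-(dimethylamino)buta-1,3-dien-2-yl]-7-methoxy-4H-chromen-4-one; 9 5,7-bis(benzyloxy)-2-ethynyl-4H-chromen-4-one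
Product: 23 5-(benzyloxy)-2-[4-(benzyloxy)phenyl]-3-{5-[5,7-bis(benzyloxy)-4-oxo-4H-chromen-2-yl]-2-hydroxyphenyl}-7-methoxy-4H-chromen-4-one, via cyclohexa-1,4-diene cycloadduct 21 (not isolated), via aryl silyl ether 22 (not isolated)
Conditions: 20 (1.5 equiv), toluene, 4 Å molecular sieves, rt → 50 °C; then HF·pyridine, THF, 0 °C → rt
Reagents that add atoms: none
Why: Proposed new method: diene 20 should add to the terminal alkyne of 9 in a concerted but asynchronous intermolecular (4+2) cycloaddition, the CH2 terminus (largest HOMO coefficient) bonding ahead to the unsubstituted alkyne carbon, which is the vinylogous acceptor position of the pyranone, while the aminomethine carbon bonds to the alkyne carbon on chromone C2; this closes ring E as a six-membered carbocycle by forming C1–C2 and C5–C6 together. The closest known reaction type is the Diels–Alder reaction of 1-amino-3-silyloxybutadienes with acetylenic esters and ketones, which aromatise to para-acyl phenols; what is untested is an alkyne activated only through the chromone enone and a diene carrying a bulky heteroaryl group on C2. 1,4-Elimination of dimethylamine from the cyclohexa-1,4-diene 21 gives the aryl silyl ether 22, and fluoride then frees the phenol. The single stereocentre of 21 (the amino-bearing carbon, formed racemic) is destroyed on aromatisation, so no stereocontrol is required. The selectivity needed is regiochemical (OH para to chromone C2), and it is secured by matched polarisation: the amino and silyloxy donors both raise the coefficient at the CH2 terminus while the pyranone carbonyl withdraws from the terminal alkyne carbon. The flavonyl group on C2, twisted out of the diene plane, should favour the s-cis conformer.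

**Step 14**
Reactants: 23 5-(benzyloxy)-2-[4-(benzyloxy)phenyl]-3-{5-[5,7-bis(benzyloxy)-4-oxo-4H-chromen-2-yl]-2-hydroxyphenyl}-7-methoxy-4H-chromen-4-one
Product: 24 5-hydroxy-3-[5-(5,7-dihydroxy-4-oxo-4H-chromen-2-yl)-2-hydroxyphenyl]-2-(4-hydroxyphenyl)-7-methoxy-4H-chromen-4-one
Conditions: H2 (1 atm), 10% Pd/C, THF–MeOH, rt
Reagents that add atoms: none
Why: catalytic hydrogenolysis cleaves the four benzyl ethers while the methyl ether and the aromatic pyranone rings, which resist hydrogenation at ambient pressure, remain.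

**Compound list**
1 | 2,4,6-trihydroxyacetophenone | CC(=O)c1c(O)cc(O)cc1O | starting material
2 | 1-[2,4-bis(benzyloxy)-6-hydroxyphenyl]ethan-1-one | CC(=O)c1c(O)cc(OCc2ccccc2)cc1OCc1ccccc1 | intermediate
3 | diethyl oxalate | CCOC(=O)C(=O)OCC | starting material
4 | ethyl 4-[2,4-bis(benzyloxy)-6-hydroxyphenyl]-2,4-dioxobutanoate (formed as its sodium enolate, not isolated) | CCOC(=O)C(=O)CC(=O)c1c(O)cc(OCc2ccccc2)cc1OCc1ccccc1 | intermediate
5 | ethyl 5,7-bis(benzyloxy)-4-oxo-4H-chromene-2-carboxylate | CCOC(=O)c1cc(=O)c2c(OCc3ccccc3)cc(OCc3ccccc3)cc2o1 | intermediate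
6 | 5,7-bis(benzyloxy)-2-(hydroxymethyl)-4H-chromen-4-one | OCc1cc(=O)c2c(OCc3ccccc3)cc(OCc3ccccc3)cc2o1 | intermediate
7 | 5,7-bis(benzyloxy)-4-oxo-4H-chromene-2-carbaldehyde | O=Cc1cc(=O)c2c(OCc3ccccc3)cc(OCc3ccccc3)cc2o1 | intermediate
8 | (trimethylsilyl)diazomethane | C[Si](C)(C)C=[N+]=[N-] | starting material
9 | 5,7-bis(benzyloxy)-2-ethynyl-4H-chromen-4-one | C#Cc1cc(=O)c2c(OCc3ccccc3)cc(OCc3ccccc3)cc2o1 | intermediate
10 | 1-(2,6-dihydroxy-4-methoxyphenyl)ethan-1-one | CC(=O)c1c(O)cc(OC)cc1O | starting material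
11 | 1-[2-(benzyloxy)-6-hydroxy-4-methoxyphenyl]ethan-1-one | CC(=O)c1c(O)cc(OC)cc1OCc1ccccc1 | intermediate
12 | 4-(benzyloxy)benzoyl chloride | O=C(Cl)c1ccc(OCc2ccccc2)cc1 | starting material
13 | 1-[2-(benzyloxy)-6-hydroxy-4-methoxyphenyl]-3-[4-(benzyloxy)phenyl]propane-1,3-dione | O=C(CC(=O)c1c(O)cc(OC)cc1OCc1ccccc1)c1ccc(OCc2ccccc2)cc1 | intermediate
14 | allyl methyl carbonate | C=CCOC(=O)OC | starting material
15 | 2-allyl-1-[2-(benzyloxy)-6-hydroxy-4-methoxyphenyl]-3-[4-(benzyloxy)phenyl]propane-1,3-dione (racemic, labile centre) | C=CCC(C(=O)c1c(O)cc(OC)cc1OCc1ccccc1)C(=O)c1ccc(OCc2ccccc2)cc1 | intermediate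
16 | 3-allyl-5-(benzyloxy)-2-[4-(benzyloxy)phenyl]-7-methoxy-4H-chromen-4-one | C=CCc1c(-c2ccc(OCc3ccccc3)cc2)oc2cc(OC)cc(OCc3ccccc3)c2c1=O | intermediate
17 | 5-(benzyloxy)-2-[4-(benzyloxy)phenyl]-7-methoxy-3-(2-oxopropyl)-4H-chromen-4-one | CC(=O)Cc1c(-c2ccc(OCc3ccccc3)cc2)oc2cc(OC)cc(OCc3ccccc3)c2c1=O | intermediate
18 | N,N-dimethylformamide dimethyl acetal | CN(C)C(OC)OC | starting material
19 | (E)-3-{5-(benzyloxy)-2-[4-(benzyloxy)phenyl]-7-methoxy-4-oxo-4H-chromen-3-yl}-4-(dimethylamino)but-3-en-2-one | CN(C)/C=C(/C(C)=O)c1c(-c2ccc(OCc3ccccc3)cc2)oc2cc(OC)cc(OCc3ccccc3)c2c1=O | intermediate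
20 | 5-(benzyloxy)-2-[4-(benzyloxy)phenyl]-3-[(1E)-3-(tert-butyldimethylsilyloxy)-1-(dimethylamino)buta-1,3-dien-2-yl]-7-methoxy-4H-chromen-4-one | CN(C)/C=C(/C(=C)O[Si](C)(C)C(C)(C)C)c1c(-c2ccc(OCc3ccccc3)cc2)oc2cc(OC)cc(OCc3ccccc3)c2c1=O | intermediate
21 | 5-(benzyloxy)-2-[4-(benzyloxy)phenyl]-3-{5-[5,7-bis(benzyloxy)-4-oxo-4H-chromen-2-yl]-2-(tert-butyldimethylsilyloxy)-6-(dimethylamino)cyclohexa-1,4-dien-1-yl}-7-methoxy-4H-chromen-4-one (racemic cycloadduct, not isolated) | CN(C)C1C(c2c(-c3ccc(OCc4ccccc4)cc3)oc3cc(OC)cc(OCc4ccccc4)c3c2=O)=C(O[Si](C)(C)C(C)(C)C)CC=C1c1cc(=O)c2c(OCc3ccccc3)cc(OCc3ccccc3)cc2o1 | intermediate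
22 | 5-(benzyloxy)-2-[4-(benzyloxy)phenyl]-3-{5-[5,7-bis(benzyloxy)-4-oxo-4H-chromen-2-yl]-2-(tert-butyldimethylsilyloxy)phenyl}-7-methoxy-4H-chromen-4-one (not isolated) | CC(C)(C)[Si](C)(C)Oc1ccc(-c2cc(=O)c3c(OCc4ccccc4)cc(OCc4ccccc4)cc3o2)cc1-c1c(-c2ccc(OCc3ccccc3)cc2)oc2cc(OC)cc(OCc3ccccc3)c2c1=O | intermediate
23 | 5-(benzyloxy)-2-[4-(benzyloxy)phenyl]-3-{5-[5,7-bis(benzyloxy)-4-oxo-4H-chromen-2-yl]-2-hydroxyphenyl}-7-methoxy-4H-chromen-4-one | COc1cc(OCc2ccccc2)c2c(=O)c(-c3cc(-c4cc(=O)c5c(OCc6ccccc6)cc(OCc6ccccc6)cc5o4)ccc3O)c(-c3ccc(OCc4ccccc4)cc3)oc2c1 | intermediate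
24 | 5-hydroxy-3-[5-(5,7-dihydroxy-4-oxo-4H-chromen-2-yl)-2-hydroxyphenyl]-2-(4-hydroxyphenyl)-7-methoxy-4H-chromen-4-one | COc1cc(O)c2c(=O)c(-c3cc(-c4cc(=O)c5c(O)cc(O)cc5o4)ccc3O)c(-c3ccc(O)cc3)oc2c1 | target

**Step count**
Total: 14 steps. Longest linear sequence: 9 steps (steps 6 to 14, from 10 to 24); the dienophile branch (steps 1 to 5) joins at step 13.

**Steps most likely to fail**

Step 13 (Proposed new method). The cycloaddition may be too slow, because the alkyne is activated only through the pyranone and the diene is hindered at C2. Hydrolysis of the diene, or conjugate addition of liberated dimethylamine to the alkyne, could then consume the partners.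
Fallback, from 20 back to the route at 24: the diene 20 would be combined with methyl propiolate, an established acetylenic ester dienophile for aminosilyloxydienes, and worked up with HF·pyridine to give methyl 3-{5-(benzyloxy)-2-[4-(benzyloxy)phenyl]-7-methoxy-4-oxo-4H-chromen-3-yl}-4-hydroxybenzoate F1. Benzylation (BnBr, K2CO3, DMF) would give the benzyl ether methyl 4-(benzyloxy)-3-{5-(benzyloxy)-2-[4-(benzyloxy)phenyl]-7-methoxy-4-oxo-4H-chromen-3-yl}benzoate F2. Claisen condensation of F2 with the dianion of acetophenone 2 [LiN(SiMe3)2, THF] would give the 1,3-diketone F3. Cyclodehydration (p-TsOH, toluene, 80 °C) would then close the second pyranone to give the pentabenzyl ether F4, and hydrogenolysis under the conditions of step 14 would give 24. Ring E is still formed by the same two bonds, and only the chromone is built afterwards.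

Step 5. The lithiated diazo reagent may add to the pyranone, or the diazo compound may undergo dipolar cycloaddition with the activated alkyne product.
Fallback, from 7 back to the route at 9: Wittig bromomethylenation of 7 (Ph3PCH2Br bromide, KOt-Bu, THF, −78 °C) would give (Z)-5,7-bis(benzyloxy)-2-(2-bromoethenyl)-4H-chromen-4-one F5. Anti-elimination of HBr with DBU in THF would then give 9 with no diazo species present.

Step 11. Condensation may occur at the unhindered methyl group instead of the methylene next to the crowded chromone C3, or it may stall.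
Fallback, from 17 back to the route at 19: soft enolisation of 17 (Me3SiOTf, Et3N, CH2Cl2) would fix the regiochemistry as the conjugated silyl enol ether (Z)-5-(benzyloxy)-2-[4-(benzyloxy)phenyl]-7-methoxy-3-[2-(trimethylsilyloxy)prop-1-en-1-yl]-4H-chromen-4-one F6. Mukaiyama-type reaction of F6 with trimethyl orthoformate (BF3·OEt2, −78 °C) would give the β-keto acetal 5-(benzyloxy)-2-[4-(benzyloxy)phenyl]-3-(1,1-dimethoxy-3-oxobutan-2-yl)-7-methoxy-4H-chromen-4-one F7. Treatment of F7 with dimethylamine in THF, with loss of two molecules of methanol, would give enaminone 19.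

**Further compounds**
F1 | step 13 | methyl 3-{5-(benzyloxy)-2-[4-(benzyloxy)phenyl]-7-methoxy-4-oxo-4H-chromen-3-yl}-4-hydroxybenzoate | COC(=O)c1ccc(O)c(-c2c(-c3ccc(OCc4ccccc4)cc3)oc3cc(OC)cc(OCc4ccccc4)c3c2=O)c1
F2 | step 13 | methyl 4-(benzyloxy)-3-{5-(benzyloxy)-2-[4-(benzyloxy)phenyl]-7-methoxy-4-oxo-4H-chromen-3-yl}benzoate | COC(=O)c1ccc(OCc2ccccc2)c(-c2c(-c3ccc(OCc4ccccc4)cc3)oc3cc(OC)cc(OCc4ccccc4)c3c2=O)c1
F3 | step 13 | 1-[2,4-bis(benzyloxy)-6-hydroxyphenyl]-3-(4-(benzyloxy)-3-{5-(benzyloxy)-2-[4-(benzyloxy)phenyl]-7-methoxy-4-oxo-4H-chromen-3-yl}phenyl)propane-1,3-dione | O=C(CC(=O)c1c(O)cc(OCc2ccccc2)cc1OCc1ccccc1)c1ccc(OCc2ccccc2)c(-c2c(-c3ccc(OCc4ccccc4)cc3)oc3cc(OC)cc(OCc4ccccc4)c3c2=O)c1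
F4 | step 13 | 5-(benzyloxy)-3-{2-(benzyloxy)-5-[5,7-bis(benzyloxy)-4-oxo-4H-chromen-2-yl]phenyl}-2-[4-(benzyloxy)phenyl]-7-methoxy-4H-chromen-4-one | COc1cc(OCc2ccccc2)c2c(=O)c(-c3cc(-c4cc(=O)c5c(OCc6ccccc6)cc(OCc6ccccc6)cc5o4)ccc3OCc3ccccc3)c(-c3ccc(OCc4ccccc4)cc3)oc2c1
F5 | step 5 | (Z)-5,7-bis(benzyloxy)-2-(2-bromoethenyl)-4H-chromen-4-one | Br/C=C\c1cc(=O)c2c(OCc3ccccc3)cc(OCc3ccccc3)cc2o1
F6 | step 11 | (Z)-5-(benzyloxy)-2-[4-(benzyloxy)phenyl]-7-methoxy-3-[2-(trimethylsilyloxy)prop-1-en-1-yl]-4H-chromen-4-one | C[Si](C)(C)O/C(C)=C\c1c(-c2ccc(OCc3ccccc3)cc2)oc2cc(OC)cc(OCc3ccccc3)c2c1=O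
F7 | step 11 | 5-(benzyloxy)-2-[4-(benzyloxy)phenyl]-3-(1,1-dimethoxy-3-oxobutan-2-yl)-7-methoxy-4H-chromen-4-one (racemic) | CC(=O)C(C(OC)OC)c1c(-c2ccc(OCc3ccccc3)cc2)oc2cc(OC)cc(OCc3ccccc3)c2c1=O
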